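(The readings are simulated from invented constants, and the scatter is random.)

Amounts come first: a charge of 0.5 mol% free catalyst has to move substrate at 0.20 M, and the question is how far it gets.

| flask | substrate | partner | free catalyst | second catalyst | remark | time |
|---|---|---|---|---|---|---|
| violet | 0.20 M | 1.3 equiv | 0.5 mol% | 13 mol% | the very flask that is asked about, followed so far |  |
| red | 0.20 M | 1.3 equiv | 0.5 mol% | 8.7 mol% | run made earlier |  |
| flask | 0.20 M | 1.30 equiv | 0.5 mol% | 13 mol% |  | 5.0 h |

- violet (time / min: target / %, substrate / %): 25.0: 39.7, 33.3; 60.0: 43.2, 31.4; 120: 43.5, 32.0; 180: 43.6, 31.2
- red (time / min: target / %, substrate / %): 2.50: 2.3, 73.7; 6.00: 9.6, 55.5; 12.0: 20.4, 41.8; 30.0: 34.5, 32.7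

(readings scatter by 0.3 percentage points)

- target taken out counts as made
- the earlier runs were read with a standard deviation of 0.3 percentage points
- "the catalyst" is free catalyst with its forms; second catalyst is a second catalyst
- additions bring no volume worth counting

- epsilon: at 5.0 h add partner, 50.0 % of the amount charged, then wait 10 h
- beta: at 5.0 h take out 90 % of the target then present, then wait 10 h
- zeta: at 5.0 h add free catalyst, 100 % of the amount charged, then wait 10 h
- theta: change nothing and wait 10 h more

1. target, in percent of the substrate first charged, at 5.0 h
2. the option that brings most further target ("none" if no option brings more than 2 percentage points) (epsilon / beta / zeta / theta / none)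
3. target present, with what was taken out counted in, in percent of the substrate first charged, after zeta
4. target present, with what was taken out counted in, in percent of the substrate first charged, after theta

We read the runs as a ladder, fastest rung first. Within minutes substrate leaves: by 2.50 min the red run shows target 2.3 %, less than the 26 percentage points of substrate gone, so an unseen form stands between them. Next the free catalyst fades. Red substrate falls at 0.0810 min⁻¹ between its first two readings and at 0.0136 min⁻¹ between its last two, a pseudo-first-order loss that slows. Target fills in over tens of minutes: violet, the flask asked about, gives 39.7 % at 25.0 min and 43.2 % at 60.0 min. Then violet stands still: up to 180 min target moves 0.4 points and substrate 0.2 points, against a scatter of 0.3 points.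

A first-order loss belongs on a logarithmic scale. Violet's last substrate, 31.2 %, lies 0.506 powers of ten below the charge. We call this the reach, the powers of ten of substrate that one charge of free catalyst takes off in its whole life. We take it to go with [free catalyst] as charged, so a new charge adds the same reach again.

Our reckoning for violet is target near 43.4 % now and after theta. Zeta adds a second reach and leaves 9.73 % substrate. Violet turned 0.634 of the substrate used into target, so zeta should bring 14 points, giving 57.2 %. Epsilon adds no reach. The unseen 25.2 % we take, less surely, as lost, so we expect nothing from beta and choose zeta.

The forecast gives 43.5 % now, 43.6 % after theta, 57 % after zeta, and chooses beta. Of the stalled target it says: “I therefore read this, less certainly, as intermediate ⇌ target equilibrium”. We part from it on beta.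

The flask gives 43.2 % now and 43.2 % after theta. Zeta brings 14 points and stands at 56.9 %; beta brings 0 points, so the best option is zeta.

    substrate + free catalyst → free catalyst + open intermediate (k = 2.30 L mol⁻¹ s⁻¹)
    second catalyst + open intermediate ⇌ catalyst intermediate (K = 9.10 L mol⁻¹, k = 0.0770 L mol⁻¹ s⁻¹)
    partner + catalyst intermediate → second catalyst + target (k = 0.900 L mol⁻¹ s⁻¹)
    free catalyst → spent catalyst (k = 0.00200 s⁻¹)
    open intermediate → side product (k = 0.00110 s⁻¹)

Free catalyst has a half-life of 5.8 min by its own decay, and substrate under the full charge of free catalyst has 5.02 min; at 300 min the flask holds substrate 31.7 % beside free catalyst 0 %. A neighbour charged with 0.050 M substrate has a quarter of this [free catalyst], so a quarter of the reach leaves 74.7 %, and that neighbour holds substrate 75 %.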